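## Structural features

The target is a labdane-type diterpenoid monoacetate: a trans-fused decalin (ring A: C1–C5 and C10; ring B: C5–C10) with a 3-methylidenepent-4-enyl chain (C11–C16) on C9. Labdane numbers are used for skeletal atoms throughout. Ring A holds two quaternary carbons, C4 (axial methyl C19, equatorial CH2OH C18) and C10 (axial methyl C20), on either side of the ring-fusion carbon C5. The two methyl groups are cis to each other, and so are the two carbon arms C18 and C9. Ring B adds four further stereocentres: C5 (H trans to C20), C6 (equatorial acetoxy), C8 (tertiary alcohol, axial methyl C17, equatorial OH) and C9 (equatorial side chain), so C4–C5–C6 and C8–C9–C10 are contiguous arrays. The fragile groups are the 2-substituted buta-1,3-diene (polymerisation, cycloaddition, oxidants), the tertiary alcohol β to the C6 oxygen (dehydration or retro-aldol at the ketone stage), and the secondary acetate beside a free primary alcohol (acyl migration). The real difficulty lies in three places: the 1,3-related quaternary centres of defined absolute configuration; the equatorial C6 oxygen, which is the opposite of what hydride attack on the open face of a C6 ketone would give; and the C8 carbinol with its axial methyl, the opposite of what direct methyl addition to a C8 ketone would give. The key step exploits the fact that C4, C5 and C10 are the two bridgeheads and the carbonyl bridge of a 1,5-dimethylbicyclo[3.3.1]nonan-9-one, in which ring A is the cyclohexanone and C18–C8–C9 is a second three-carbon bridge drawn from acrolein and cut later between C8 and C18. The same bicyclic frame is used twice more before it is opened, to place the C9 side chain on its exposed face and to equilibrate C5 against that chain.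

## Logic of the disconnections

**28 to 27.** The C13=C16 and C14=C15 bonds are cut in the sense of an ene–yne cross-metathesis, because the diene would not survive ozone, peroxide or one-electron reductants. The side chain becomes a plain terminal alkyne. The forward step must tolerate two free hydroxyls and the acetate.

**27 to 26 to 25.** The O–Si bond at C18 and the O–acetyl bond at C6 are cut. The silyl ether is what lets the C6 hydroxyl be acylated alone. The forward steps must stop at the secondary alcohol and must remove silicon without moving the acetyl group.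

**25 to 24 to 23 to 22.** The C6–H bond, then the C7–H bond, then the C7–O and C8–O bonds of an epoxide are removed, which leads back to an enone. In the enone, an oxygen nucleophile can choose the face of C8 opposite C20 and an electron-transfer reduction can choose the equatorial C6 alcohol. The demands are face-selective epoxidation, reductive opening without dehydration, and thermodynamic control at C6.

**22 to 20.** The C7=C8 bond is cut as an aldol condensation, which opens ring B to a monocyclic 1,5-diketone. The forward step must close in one of two possible senses and must not epimerise C9.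

**20 to 19 to 17.** C8 and C18 are rejoined as a trisubstituted alkene inside a bicycle (retro-ozonolysis). Both arms then belong to one ring, and because the alkene is trisubstituted the termini emerge at different oxidation levels (aldehyde and methyl ketone). The forward step must cleave the alkene in the presence of the alkyne and reduce only the aldehyde.

**17 to 14 to 12.** The C6–C7 bond (methyl addition to a nitrile) and the C5–C6 bond (reductive cyanation of a ketone) are cut, which returns the bridging ketone. The hindered ketone must accept a one-carbon unit, and the C5 configuration must come from equilibration.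

**12 to 11 to 10.** The C18–H bond is exchanged for C18–O and then C18=O. The ketone is what allows C9 and C17 to be attached. The forward steps need a regiospecific enol triflate and its hydrogenolysis.

**10 to 6 and 7.** The C9–C11 and C8–C17 bonds are cut (conjugate addition, then enolate methylation). The side chain and C17 then come from simple reagents. The addition must occur on the exposed face of the bridge to set C9.

**6 to 4.** Only oxidation level changes (C18–OH to ketone, C8–C9 to alkene). The carbinol stereocentre disappears. The oxidant must not be basic.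

**4 to 1 and 2.** The C9–C10 and C4–C18 bonds are cut (Michael addition, then aldol). This removes the bridge, both quaternary centres and all remaining stereochemistry. The forward step must choose one enolate face.

## Other disconnections considered

**Alternative 1:** The cut is C5–C10 and C3–C4, so that both rings come from an open chain. The forward key step is an intramolecular Diels–Alder reaction of the acyclic trienoate A1 (diene C10=C1–C2=C3 linked through C9–C8(=O)–C7–C6 to the dienophile C4=C5), on heating or with Me2AlCl, to give the trans-fused octalin ester A2.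
- In its favour: two rings, two C–C bonds and C4, C5 and C10 arise in one step, and the C4/C5 relationship follows stereospecifically from the alkene geometry. The C6 oxygen is already in place with its configuration fixed, so no late reduction of a C6 ketone is needed; on this point the alternative is the better plan.
- Against it here: the diene terminus C10 is fully substituted and must bond to a trisubstituted dienophile while two quaternary carbons form. Facial and endo/exo selectivity must be relayed from C6 and C9 through a flexible tether. C9 sits α to the C8 ketone and could epimerise under the Lewis acid. The C1=C2 bond, the ester, the C8 ketone and the short C11–C12 arm all still need work afterwards.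
- Comparison: structurally the alternative builds more skeleton per step (better). Mechanistically it is a concerted cycloaddition whose facial outcome is only biased, whereas the bridge of the chosen plan makes the cis relationship of C4 and C10 a geometric necessity. In step economy the gain is likely to be spent on assembling A1 (two stereocentres, three defined alkenes), so similar length is expected.

**Alternative 2:** The cut is C9–C10 and C7–C8, with the dienophile tied to the C18 oxygen. The forward key step is a thermal intramolecular Diels–Alder reaction of the dienyl but-2-ynoate A3 to the lactone-bridged cyclohexa-1,4-diene A4, in which a seven-membered lactone temporarily links C18 and C9 through C11.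
- In its favour: the ester tether forces C10 to form on the face of C18, the same logic as the temporary bridge of the chosen plan (equal). C17 and C11 arrive in the same step. The C5=C6 bond of A4 invites hydroboration from the face opposite C20, which would set C5–H and the equatorial C6–OH together; here the alternative is better than the chosen late reduction.
- Against it here: the diene is tetrasubstituted at its ring double bond and flanked by quaternary C4, and the cycloaddition must create a quaternary centre through a medium-ring transition state. The quaternary C4 of A3 must be made enantiopure beforehand, whereas the chosen key step creates it from a commercial ketone. C9 is trigonal in A4, so C9–H and the C8 carbinol must be fashioned from a tetrasubstituted alkene beside a second ring alkene. C11 is at the acid level and five carbons short of the side chain.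
- Comparison: equal in the use of a temporary ring, better at C5/C6, worse at C8/C9 and in access to the substrate; no shorter overall.

**Alternative 3:** The cut is C9–C10 alone. The forward key step is a light-induced (about 300 nm) conrotatory 6π-electrocyclisation of the silylene-bridged trienol ether A5 (C10=C5–C6=C7–C8=C9, with C5 and C8 cis on the central double bond) to the cyclohexa-1,3-dienol ether A6. One correction to the usual label: with the silyloxy group on C6, that central double bond is E by the sequence rule, although it corresponds to the Z bond of previtamin D.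
- In its favour: orbital symmetry fixes H-9 and the C10 methyl trans, as required, without steric arguments. C17, the C6 oxygen and the butynyl chain are already present. Hydrolysis of A6 would lead to the same kind of 6-oxo-7-ene as 22, so the endgames, including the final ene–yne metathesis, coincide (equal from that point on).
- Against it here: such photocyclisations are reversible and compete with double-bond isomerisation, so a photostationary mixture is to be expected. The two conrotatory senses give two diastereomers relative to C4, and only that distant centre and the silylene ring can bias them. A5 needs the quaternary C4 centre enantiopure and three defined double bonds.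
- Comparison: better in the C9/C10 relationship, equal in the endgame, worse in absolute control and in access to the substrate.

Key step: step 1

Assumption: the cinchonidine-derived ammonium salt is taken to give the (1R,5S) bridgeheads of 4; if the sense of induction were opposite, the pseudoenantiomeric cinchonine-derived salt would be used.

## Route

Step 1
Reactants: 1 2,6-dimethylcyclohexanone (commercial cis/trans mixture); 2 prop-2-enal (acrolein)
Product: 4 (1R,2R,5S)-2-hydroxy-1,5-dimethylbicyclo[3.3.1]nonan-9-one, via Michael adduct 3 (not isolated)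
Conditions: N-(9-anthracenylmethyl)cinchonidinium bromide (10 mol%), CsOH·H2O, PhMe, slow addition of 2, −40 → −20 °C
Reagents that add atoms: none
Why: Proposed new method: a chiral quaternary ammonium cation is asked to pair with the tetrasubstituted enolate generated from 1 at the surface of the solid base and to shield one enolate face while it adds to 2 in a Michael reaction, which forms the C9–C10 bond and the first quaternary centre (adduct 3); the closest known reaction types are the racemic base-mediated Michael–aldol α,α′-annulation of 2,6-dialkylcyclohexanones with enals and cinchona-ammonium phase-transfer Michael additions of more acidic cyclic ketones and β-keto esters. Proton transfer then moves the enolate to the other α-carbon, which adds to the tethered aldehyde in a 6-(enolexo)-exo-trig aldol closure that forms C4–C18 and the second six-membered ring. Because a three-carbon bridge can only span one face of the cyclohexanone, the configuration of C1 in 4 is dictated by that of C5 and both methyl groups are forced onto the opposite face; C5 is therefore under catalyst control, C1 under control of the tether, and the carbinol centre C2 is of no consequence (it can equilibrate by retro-aldol/aldol and is destroyed in step 2). Both diastereomers of 1 give the same enolate, so the commercial mixture converges. The only selectivity that has to be earned is the enolate face in the Michael step; the bicyclic framework secures everything else, and slow addition of 2 at low temperature limits its base-induced polymerisation.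

Step 2
Reactants: 4 (1R,2R,5S)-2-hydroxy-1,5-dimethylbicyclo[3.3.1]nonan-9-one
Product: 6 (1R,5S)-1,5-dimethylbicyclo[3.3.1]non-3-ene-2,9-dione, via dione 5 (not isolated)
Conditions: 2-iodoxybenzoic acid (4 equiv), DMSO/PhF, 25 → 75 °C
Reagents that add atoms: none
Why: Excess 2-iodoxybenzoic acid first oxidises the secondary alcohol to dione 5 and then, on warming, dehydrogenates the only enolisable α,β-pair (C3–C4), the known one-pot alcohol-to-enone oxidation with this reagent; the conditions are not basic, so retro-aldol opening of 4 is avoided, the carbinol centre disappears and the two quaternary centres have no adjacent hydrogen through which to epimerise.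

Step 3
Reactants: 6 (1R,5S)-1,5-dimethylbicyclo[3.3.1]non-3-ene-2,9-dione; 7 (4-bromobut-1-yn-1-yl)trimethylsilane
Product: 10 (1R,4R,5S)-1,3,5-trimethyl-4-[4-(trimethylsilyl)but-3-yn-1-yl]bicyclo[3.3.1]nonane-2,9-dione (either configuration at C3), via Grignard reagent 8 (not isolated), via magnesium enolate 9 (not isolated)
Conditions: 7, Mg, THF, 23 °C; then 6, CuBr·SMe2 (20 mol%), THF, −78 °C; then MeI, DMPU, −78 → 0 °C
Reagents that add atoms: iodomethane, CI
Why: Copper-catalysed conjugate addition of the Grignard reagent to the enone followed by C-methylation of the magnesium enolate (tandem conjugate addition–enolate alkylation); the nucleophile should enter C4 from the face of the one-atom carbonyl bridge because the other face is screened by the saturated three-carbon bridge, which is the configuration needed at C9 of the target, while the configuration of the methyl-bearing C3 is irrelevant because it becomes trigonal in step 4.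

Step 4
Reactants: 10 (1R,4R,5S)-1,3,5-trimethyl-4-[4-(trimethylsilyl)but-3-yn-1-yl]bicyclo[3.3.1]nonane-2,9-dione
Product: 11 (1R,4R,5S)-1,3,5-trimethyl-9-oxo-4-[4-(trimethylsilyl)but-3-yn-1-yl]bicyclo[3.3.1]non-2-en-2-yl trifluoromethanesulfonate
Conditions: KN(SiMe3)2, THF, −78 → 0 °C; then PhNTf2, −78 → 23 °C
Reagents that add atoms: N-phenylbis(trifluoromethanesulfonimide), O=S(=O)(N(c1ccccc1)S(=O)(=O)C(F)(F)F)C(F)(F)F
Why: C3 carries the only enolisable hydrogen of 10, so deprotonation and O-sulfonylation of the potassium enolate can give only the tetrasubstituted enol triflate (regiospecific enol triflate formation); the bridging ketone cannot enolise.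

Step 5
Reactants: 11 (1R,4R,5S)-1,3,5-trimethyl-9-oxo-4-[4-(trimethylsilyl)but-3-yn-1-yl]bicyclo[3.3.1]non-2-en-2-yl trifluoromethanesulfonate
Product: 12 (1R,4R,5S)-1,3,5-trimethyl-4-[4-(trimethylsilyl)but-3-yn-1-yl]bicyclo[3.3.1]non-2-en-9-one
Conditions: Pd(OAc)2 (5 mol%), PPh3 (10 mol%), HCO2H, n-Bu3N, DMF, 60 °C
Reagents that add atoms: none
Why: Palladium-catalysed hydrogenolysis of the enol triflate with formate as hydride source (oxidative addition, formate exchange, decarboxylation, reductive elimination) replaces C–O by C–H and leaves the bridging ketone and the silylalkyne untouched; the trisubstituted alkene so formed is the latent C8/C18 cleavage site.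

Step 6
Reactants: 12 (1R,4R,5S)-1,3,5-trimethyl-4-[4-(trimethylsilyl)but-3-yn-1-yl]bicyclo[3.3.1]non-2-en-9-one
Product: 14 (1R,4R,5S)-4-(but-3-yn-1-yl)-1,3,5-trimethylbicyclo[3.3.1]non-2-ene-9-carbonitrile (both C9 epimers), via silylated nitrile 13 (not isolated)
Conditions: TosMIC, KOtBu, DME, EtOH (2 equiv), 0 → 40 °C; then K2CO3, MeOH, 23 °C
Reagents that add atoms: p-toluenesulfonylmethyl isocyanide (TosMIC), Cc1ccc(cc1)S(=O)(=O)C[N+]#[C-]
Why: van Leusen reductive cyanation: the TosMIC anion adds to the bridging ketone, the only carbonyl group present and one whose flanking methyl groups lie in the carbonyl plane and not over its faces, and the oxazoline intermediate collapses with loss of sulfinate and formate to the nitrile, a one-carbon homologation that installs C6; the C9 configuration comes from an unselective protonation and is corrected in step 7, and the carbonate/methanol treatment removes the alkynyl silyl group.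

Step 7
Reactants: 14 (1R,4R,5S)-4-(but-3-yn-1-yl)-1,3,5-trimethylbicyclo[3.3.1]non-2-ene-9-carbonitrile
Product: 17 1-[(1R,4R,5S,9R)-4-(but-3-yn-1-yl)-1,3,5-trimethylbicyclo[3.3.1]non-2-en-9-yl]ethan-1-one, via methyl ketimine 15 (not isolated), via epimeric methyl ketone 16 (not isolated)
Conditions: MeLi (4 equiv), Et2O, 0 → 23 °C; 2 M HCl, THF, 23 °C; then NaOMe, MeOH, 50 °C
Reagents that add atoms: methyllithium, [Li]C; water, O
Why: Methyllithium, after deprotonating the terminal alkyne, adds to the nitrile and acid hydrolysis of the ketimine gives the methyl ketone (nitrile-to-ketone conversion), supplying C7; methoxide then equilibrates the enolisable C9 centre, and the acetyl group should settle on the face of the saturated bridge because the other face holds the syn-axial butynyl chain at C4, which is the configuration that becomes the trans ring fusion.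

Step 8
Reactants: 17 1-[(1R,4R,5S,9R)-4-(but-3-yn-1-yl)-1,3,5-trimethylbicyclo[3.3.1]non-2-en-9-yl]ethan-1-one
Product: 19 (3S)-3-[(1S,2S,3S)-2-acetyl-3-(hydroxymethyl)-1,3-dimethylcyclohexyl]hept-6-yn-2-one, via keto aldehyde 18 (not isolated)
Conditions: O3, CH2Cl2/MeOH, −78 °C; Me2S, −78 → 23 °C; then NaBH4, EtOH/CH2Cl2, −78 °C
Reagents that add atoms: ozone, [O-][O+]=O
Why: Ozone attacks the electron-rich trisubstituted alkene far faster than the terminal alkyne, and cleavage gives an aldehyde at one terminus and a methyl ketone at the other, so the two arms are differentiated by the substitution pattern of the alkene; at −78 °C NaBH4 reduces the aldehyde and spares both ketones (chemoselective aldehyde reduction), and no stereocentre is touched.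

Step 9
Reactants: 19 (3S)-3-[(1S,2S,3S)-2-acetyl-3-(hydroxymethyl)-1,3-dimethylcyclohexyl]hept-6-yn-2-one
Product: 20 (3S)-3-[(1S,2S,3S)-2-acetyl-3-({[tert-butyl(dimethyl)silyl]oxy}methyl)-1,3-dimethylcyclohexyl]hept-6-yn-2-one
Conditions: TBSCl, imidazole, DMF, 23 °C
Reagents that add atoms: tert-butyldimethylsilyl chloride, CC(C)(C)[Si](C)(C)Cl
Why: Standard silylation of the primary neopentyl alcohol, so that only the C6 hydroxyl is free at the acetylation stage; any ring–chain tautomerism of 19 with the neighbouring acetyl group is drained through the open form.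

Step 10
Reactants: 20 (3S)-3-[(1S,2S,3S)-2-acetyl-3-({[tert-butyl(dimethyl)silyl]oxy}methyl)-1,3-dimethylcyclohexyl]hept-6-yn-2-one
Product: 22 (4R,4aS,8S,8aS)-4-(but-3-yn-1-yl)-8-({[tert-butyl(dimethyl)silyl]oxy}methyl)-3,4a,8-trimethyl-4a,5,6,7,8,8a-hexahydronaphthalen-1(4H)-one, via ketol 21 (not isolated)
Conditions: NaOMe, MeOH, 0 → 40 °C
Reagents that add atoms: none
Why: Intramolecular aldol condensation of the 1,5-diketone (6-(enolexo)-exo-trig addition, then E1cB dehydration): the enolate of the acetyl methyl group adds to the side-arm ketone, whereas the reverse mode would have to attack the acetyl carbonyl wedged between two quaternary carbons and would push its methyl group against the silyloxymethyl arm, so the desired enone should dominate kinetically and thermodynamically; the methine α to the side-arm ketone is deprotonated far more slowly than the methyl groups, which is expected to preserve C4, and the ring fusion is the thermodynamically preferred trans one.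

Step 11
Reactants: 22 (4R,4aS,8S,8aS)-4-(but-3-yn-1-yl)-8-({[tert-butyl(dimethyl)silyl]oxy}methyl)-3,4a,8-trimethyl-4a,5,6,7,8,8a-hexahydronaphthalen-1(4H)-one
Product: 23 (2R,3R,4S,4aS,8S,8aS)-4-(but-3-yn-1-yl)-8-({[tert-butyl(dimethyl)silyl]oxy}methyl)-2,3-epoxy-3,4a,8-trimethyloctahydronaphthalen-1(2H)-one (epoxide oxygen cis to H-4 and H-8a)
Conditions: 30% H2O2, NaOH (aq), MeOH, 0 → 23 °C
Reagents that add atoms: hydrogen peroxide, OO
Why: Nucleophilic (Weitz–Scheffer) epoxidation: hydroperoxide adds to the enone β-carbon from the face opposite the axial angular methyl group, which blocks the other face in a 1,3-diaxial sense, and ring closure gives the epoxide on that face; this fixes the C–O configuration of the future tertiary alcohol.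

Step 12
Reactants: 23 (2R,3R,4S,4aS,8S,8aS)-4-(but-3-yn-1-yl)-8-({[tert-butyl(dimethyl)silyl]oxy}methyl)-2,3-epoxy-3,4a,8-trimethyloctahydronaphthalen-1(2H)-one
Product: 24 (3S,4S,4aS,8S,8aS)-4-(but-3-yn-1-yl)-8-({[tert-butyl(dimethyl)silyl]oxy}methyl)-3-hydroxy-3,4a,8-trimethyloctahydronaphthalen-1(2H)-one
Conditions: SmI2 (2.5 equiv), THF/MeOH, −90 °C
Reagents that add atoms: none
Why: Samarium diiodide transfers an electron to the ketone, the ketyl opens the epoxide at the α-carbon and the samarium enolate is protonated by methanol (reductive opening of an α,β-epoxy ketone), which gives the β-hydroxy ketone with the tertiary C–O bond and its configuration intact; the low temperature suppresses dehydration and retro-aldol cleavage.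

Step 13
Reactants: 24 (3S,4S,4aS,8S,8aS)-4-(but-3-yn-1-yl)-8-({[tert-butyl(dimethyl)silyl]oxy}methyl)-3-hydroxy-3,4a,8-trimethyloctahydronaphthalen-1(2H)-one
Product: 25 (1R,3S,4S,4aR,8S,8aS)-4-(but-3-yn-1-yl)-8-({[tert-butyl(dimethyl)silyl]oxy}methyl)-3,4a,8-trimethyldecahydronaphthalene-1,3-diol
Conditions: SmI2 (5 equiv), H2O, Et3N, THF, 23 °C
Reagents that add atoms: none
Why: Single-electron reduction of the ketone with SmI2/water/amine passes through a ketyl and a configurationally mobile organosamarium, which is expected to give the thermodynamically preferred equatorial alcohol (the axial epimer would face three syn-axial methyl groups), whereas hydride reagents would attack the open face and give the axial epimer; the isolated alkyne, the silyl ether and the tertiary alcohol are not reduced under these conditions.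

Step 14
Reactants: 25 (1R,3S,4S,4aR,8S,8aS)-4-(but-3-yn-1-yl)-8-({[tert-butyl(dimethyl)silyl]oxy}methyl)-3,4a,8-trimethyldecahydronaphthalene-1,3-diol
Product: 26 (1R,3S,4S,4aR,8S,8aS)-4-(but-3-yn-1-yl)-8-({[tert-butyl(dimethyl)silyl]oxy}methyl)-3-hydroxy-3,4a,8-trimethyldecahydronaphthalen-1-yl acetate
Conditions: Ac2O, pyridine, DMAP (cat.), CH2Cl2, 0 → 23 °C
Reagents that add atoms: acetic anhydride, CC(=O)OC(C)=O
Why: DMAP-catalysed acylation acetylates the secondary alcohol; the tertiary alcohol reacts much more slowly under these conditions and the primary alcohol is masked.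

Step 15
Reactants: 26 (1R,3S,4S,4aR,8S,8aS)-4-(but-3-yn-1-yl)-8-({[tert-butyl(dimethyl)silyl]oxy}methyl)-3-hydroxy-3,4a,8-trimethyldecahydronaphthalen-1-yl acetate
Product: 27 (1R,3S,4S,4aR,8S,8aS)-4-(but-3-yn-1-yl)-3-hydroxy-8-(hydroxymethyl)-3,4a,8-trimethyldecahydronaphthalen-1-yl acetate
Conditions: HF·pyridine, THF/pyridine, 0 → 23 °C
Reagents that add atoms: none
Why: Fluoride cleaves the primary silyl ether under buffered, non-basic conditions, which should avoid migration of the acetyl group to the liberated primary hydroxyl and leaves the tertiary alcohol and the alkyne alone.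

Step 16
Reactants: 27 (1R,3S,4S,4aR,8S,8aS)-4-(but-3-yn-1-yl)-3-hydroxy-8-(hydroxymethyl)-3,4a,8-trimethyldecahydronaphthalen-1-yl acetate
Product: 28 (1R,3S,4S,4aR,8S,8aS)-3-hydroxy-8-(hydroxymethyl)-3,4a,8-trimethyl-4-(3-methylidenepent-4-en-1-yl)decahydronaphthalen-1-yl acetate (target)
Conditions: second-generation Grubbs catalyst (5 mol%), ethylene (1 atm), CH2Cl2, 40 °C
Reagents that add atoms: ethylene, C=C
Why: Ene–yne cross-metathesis with ethylene: the ruthenium methylidene adds to the terminal alkyne, the vinylcarbene formed is intercepted by ethylene and the 2-substituted buta-1,3-diene is released; free hydroxyl groups and esters are tolerated, and placing this step last keeps the diene away from ozone, peroxide and samarium reagents.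

## Compound list

1 | 2,6-dimethylcyclohexanone (commercial cis/trans mixture, cis isomer drawn) | C[C@H]1CCC[C@@H](C)C1=O | starting material
2 | prop-2-enal (acrolein) | C=CC=O | starting material
3 | 3-[(1S)-1,3-dimethyl-2-oxocyclohexyl]propanal (either configuration at ring C3) | O=CCC[C@]1(C)CCCC(C)C1=O | intermediate (not isolated)
4 | (1R,2R,5S)-2-hydroxy-1,5-dimethylbicyclo[3.3.1]nonan-9-one | C1[C@]2(C)CCC[C@@](C)(C2=O)[C@H](O)C1 | intermediate
5 | (1R,5S)-1,5-dimethylbicyclo[3.3.1]nonane-2,9-dione | C1[C@]2(C)CCC[C@@](C)(C2=O)C(=O)C1 | intermediate (not isolated)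
6 | (1R,5S)-1,5-dimethylbicyclo[3.3.1]non-3-ene-2,9-dione | O=C1C=C[C@]2(C)CCC[C@@]1(C)C2=O | intermediate
7 | (4-bromobut-1-yn-1-yl)trimethylsilane | C[Si](C)(C)C#CCCBr | starting material
8 | [4-(trimethylsilyl)but-3-yn-1-yl]magnesium bromide | C[Si](C)(C)C#CCC[Mg]Br | intermediate (not isolated)
9 | bromomagnesium (1R,4R,5S)-1,5-dimethyl-9-oxo-4-[4-(trimethylsilyl)but-3-yn-1-yl]bicyclo[3.3.1]non-2-en-2-olate | C[Si](C)(C)C#CCC[C@@H]1C=C(O[Mg]Br)[C@@]2(C)CCC[C@]1(C)C2=O | intermediate (not isolated)
10 | (1R,4R,5S)-1,3,5-trimethyl-4-[4-(trimethylsilyl)but-3-yn-1-yl]bicyclo[3.3.1]nonane-2,9-dione (either configuration at C3) | C[Si](C)(C)C#CCC[C@@H]1C(C)C(=O)[C@@]2(C)CCC[C@]1(C)C2=O | intermediate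
11 | (1R,4R,5S)-1,3,5-trimethyl-9-oxo-4-[4-(trimethylsilyl)but-3-yn-1-yl]bicyclo[3.3.1]non-2-en-2-yl trifluoromethanesulfonate | C[Si](C)(C)C#CCC[C@@H]1C(C)=C(OS(=O)(=O)C(F)(F)F)[C@@]2(C)CCC[C@]1(C)C2=O | intermediate
12 | (1R,4R,5S)-1,3,5-trimethyl-4-[4-(trimethylsilyl)but-3-yn-1-yl]bicyclo[3.3.1]non-2-en-9-one | C[Si](C)(C)C#CCC[C@@H]1C(C)=C[C@@]2(C)CCC[C@]1(C)C2=O | intermediate
13 | (1R,4R,5S)-1,3,5-trimethyl-4-[4-(trimethylsilyl)but-3-yn-1-yl]bicyclo[3.3.1]non-2-ene-9-carbonitrile (both C9 epimers) | C[Si](C)(C)C#CCC[C@@H]1C(C)=C[C@@]2(C)CCC[C@]1(C)C2C#N | intermediate (not isolated)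
14 | (1R,4R,5S)-4-(but-3-yn-1-yl)-1,3,5-trimethylbicyclo[3.3.1]non-2-ene-9-carbonitrile (both C9 epimers) | C#CCC[C@@H]1C(C)=C[C@@]2(C)CCC[C@]1(C)C2C#N | intermediate
15 | 1-[(1R,4R,5S)-4-(but-3-yn-1-yl)-1,3,5-trimethylbicyclo[3.3.1]non-2-en-9-yl]ethan-1-imine (both C9 epimers) | C#CCC[C@@H]1C(C)=C[C@@]2(C)CCC[C@]1(C)C2C(C)=N | intermediate (not isolated)
16 | 1-[(1R,4R,5S)-4-(but-3-yn-1-yl)-1,3,5-trimethylbicyclo[3.3.1]non-2-en-9-yl]ethan-1-one (mixture of C9 epimers) | C#CCC[C@@H]1C(C)=C[C@@]2(C)CCC[C@]1(C)C2C(C)=O | intermediate (not isolated)
17 | 1-[(1R,4R,5S,9R)-4-(but-3-yn-1-yl)-1,3,5-trimethylbicyclo[3.3.1]non-2-en-9-yl]ethan-1-one (acetyl on the face of the saturated bridge) | C#CCC[C@@H]1C(C)=C[C@@]2(C)CCC[C@]1(C)[C@@H]2C(C)=O | intermediate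
18 | (1S,2S,3S)-2-acetyl-1,3-dimethyl-3-[(3S)-2-oxohept-6-yn-3-yl]cyclohexane-1-carbaldehyde | C#CCC[C@H](C(C)=O)[C@]1(C)CCC[C@](C)(C=O)[C@H]1C(C)=O | intermediate (not isolated)
19 | (3S)-3-[(1S,2S,3S)-2-acetyl-3-(hydroxymethyl)-1,3-dimethylcyclohexyl]hept-6-yn-2-one | C#CCC[C@H](C(C)=O)[C@]1(C)CCC[C@](C)(CO)[C@H]1C(C)=O | intermediate
20 | (3S)-3-[(1S,2S,3S)-2-acetyl-3-({[tert-butyl(dimethyl)silyl]oxy}methyl)-1,3-dimethylcyclohexyl]hept-6-yn-2-one | C#CCC[C@H](C(C)=O)[C@]1(C)CCC[C@](C)(CO[Si](C)(C)C(C)(C)C)[C@H]1C(C)=O | intermediate
21 | (4S,4aS,8S,8aS)-4-(but-3-yn-1-yl)-8-({[tert-butyl(dimethyl)silyl]oxy}methyl)-3-hydroxy-3,4a,8-trimethyloctahydronaphthalen-1(2H)-one (either configuration at C3) | C#CCC[C@@H]1C(C)(O)CC(=O)[C@@H]2[C@@](C)(CO[Si](C)(C)C(C)(C)C)CCC[C@@]12C | intermediate (not isolated)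
22 | (4R,4aS,8S,8aS)-4-(but-3-yn-1-yl)-8-({[tert-butyl(dimethyl)silyl]oxy}methyl)-3,4a,8-trimethyl-4a,5,6,7,8,8a-hexahydronaphthalen-1(4H)-one | C#CCC[C@@H]1C(C)=CC(=O)[C@@H]2[C@@](C)(CO[Si](C)(C)C(C)(C)C)CCC[C@@]12C | intermediate
23 | (2R,3R,4S,4aS,8S,8aS)-4-(but-3-yn-1-yl)-8-({[tert-butyl(dimethyl)silyl]oxy}methyl)-2,3-epoxy-3,4a,8-trimethyloctahydronaphthalen-1(2H)-one | C#CCC[C@@H]1[C@@]3(C)O[C@H]3C(=O)[C@@H]2[C@@](C)(CO[Si](C)(C)C(C)(C)C)CCC[C@@]12C | intermediate
24 | (3S,4S,4aS,8S,8aS)-4-(but-3-yn-1-yl)-8-({[tert-butyl(dimethyl)silyl]oxy}methyl)-3-hydroxy-3,4a,8-trimethyloctahydronaphthalen-1(2H)-one | C#CCC[C@@H]1[C@@](C)(O)CC(=O)[C@@H]2[C@@](C)(CO[Si](C)(C)C(C)(C)C)CCC[C@@]12C | intermediate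
25 | (1R,3S,4S,4aR,8S,8aS)-4-(but-3-yn-1-yl)-8-({[tert-butyl(dimethyl)silyl]oxy}methyl)-3,4a,8-trimethyldecahydronaphthalene-1,3-diol | C#CCC[C@@H]1[C@@](C)(O)C[C@@H](O)[C@@H]2[C@@](C)(CO[Si](C)(C)C(C)(C)C)CCC[C@@]12C | intermediate
26 | (1R,3S,4S,4aR,8S,8aS)-4-(but-3-yn-1-yl)-8-({[tert-butyl(dimethyl)silyl]oxy}methyl)-3-hydroxy-3,4a,8-trimethyldecahydronaphthalen-1-yl acetate | C#CCC[C@@H]1[C@@](C)(O)C[C@@H](OC(C)=O)[C@@H]2[C@@](C)(CO[Si](C)(C)C(C)(C)C)CCC[C@@]12C | intermediate
27 | (1R,3S,4S,4aR,8S,8aS)-4-(but-3-yn-1-yl)-3-hydroxy-8-(hydroxymethyl)-3,4a,8-trimethyldecahydronaphthalen-1-yl acetate | C#CCC[C@@H]1[C@@](C)(O)C[C@@H](OC(C)=O)[C@@H]2[C@@](C)(CO)CCC[C@@]12C | intermediate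
28 | (1R,3S,4S,4aR,8S,8aS)-3-hydroxy-8-(hydroxymethyl)-3,4a,8-trimethyl-4-(3-methylidenepent-4-en-1-yl)decahydronaphthalen-1-yl acetate | C=CC(=C)CC[C@H]1[C@]2(C)CCC[C@](C)(CO)[C@H]2[C@H](OC(C)=O)C[C@]1(C)O | target

## Step count and least certain steps

Total: 16 steps. Longest linear sequence: 16 steps from 1 and 2; the side-chain reagent 7 is commercial and enters in step 3.

**Step 1 (key step).** The most likely failures are poor facial discrimination, because a simple ketone enolate forms only a loose ion pair with the ammonium cation, and low conversion, because the ketone is weakly acidic under phase-transfer conditions and base-induced polymerisation of the enal can take over. The fallback uses known chemistry and sets out from 1 and 2. The annulation is run with an achiral phase-transfer base (KOH, Bu4NBr, PhMe) to give the racemic alcohol F1. Acylation with (1S)-camphanic chloride and pyridine, followed by separation of the diastereomeric esters, gives the camphanate F2 of the required enantiomer. Methanolysis (K2CO3, MeOH) releases the alcohol, and the route is rejoined at 4.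

**Step 4.** Enolisation of the hindered methine of 10, which sits between a quaternary bridgehead and the side-chain carbon, may be slow or incomplete, so that triflation stalls. The fallback sets out from 6 and avoids this deprotonation. α-Iodination (I2, pyridine) gives the iodo enedione F3. Palladium-catalysed methylation (MeB(OH)2, Pd(PPh3)4, K2CO3) gives the 3-methyl enedione F4. Conjugate addition of 8 to F4 then generates the tetrasubstituted enolate directly, and trapping with PhNTf2 returns the route at 11.

**Step 6.** The isocyanide anion may fail to add to the doubly flanked ketone, or the intermediate may divert to the alkoxy-oxazoline and not the nitrile. The fallback sets out from 12. 1-Ethoxyvinyllithium (from ethyl vinyl ether and t-BuLi) adds to the ketone to give the ethoxyvinyl carbinol F5. Dilute HCl unmasks the α-hydroxy methyl ketone F6. SmI2 in THF/MeOH removes the tertiary hydroxyl reductively to give the silylated methyl ketone F7. NaOMe in MeOH then equilibrates C9 and removes the alkynyl silyl group, returning the route at 17.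

**Step 10.** The E1cB dehydration may need forcing alkoxide conditions, under which the stereocentre bearing the butynyl chain (α to the side-arm ketone before closure, γ to the enone after) can epimerise. The fallback sets out from 20 and splits the step. Catalytic KOtBu in THF at −20 °C is used only for the aldol addition, and the ketol 21 is isolated. It is then dehydrated under neutral conditions by syn-elimination with methyl N-(triethylammoniosulfonyl)carbamate (Burgess reagent) in PhMe, rejoining at 22. This detour makes no compound outside the list (entry F0).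

**Step 13.** Facial selectivity may be poor, giving the axial alcohol, or the β-hydroxy ketone may undergo retro-aldol cleavage in the amine medium. The fallback sets out from 24. Kinetic reduction with NaBH4 gives the axial alcohol F8. Meerwein–Ponndorf–Verley/Oppenauer equilibration (Al(OiPr)3, catalytic acetone, i-PrOH/PhMe, reflux) then moves it to the more stable equatorial epimer, rejoining at 25.

## Further compounds

F1 | step 1 | racemic 2-hydroxy-1,5-dimethylbicyclo[3.3.1]nonan-9-one | CC12CCCC(C)(C1=O)C(O)CC2
F2 | step 1 | (1R,2R,5S)-1,5-dimethyl-9-oxobicyclo[3.3.1]nonan-2-yl (1S,4R)-4,7,7-trimethyl-3-oxo-2-oxabicyclo[2.2.1]heptane-1-carboxylate | C1[C@]2(C)CCC[C@@](C)(C2=O)[C@H](OC(=O)[C@@]34CC[C@@](C)(C(=O)O3)C4(C)C)C1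
F3 | step 4 | (1S,5S)-3-iodo-1,5-dimethylbicyclo[3.3.1]non-3-ene-2,9-dione | O=C1C(I)=C[C@]2(C)CCC[C@@]1(C)C2=O
F4 | step 4 | (1R,5S)-1,3,5-trimethylbicyclo[3.3.1]non-3-ene-2,9-dione | O=C1C(C)=C[C@]2(C)CCC[C@@]1(C)C2=O
F5 | step 6 | (1R,4R,5S)-9-(1-ethoxyethenyl)-1,3,5-trimethyl-4-[4-(trimethylsilyl)but-3-yn-1-yl]bicyclo[3.3.1]non-2-en-9-ol (either configuration at C9) | C[Si](C)(C)C#CCC[C@@H]1C(C)=C[C@@]2(C)CCC[C@]1(C)C2(O)C(=C)OCC
F6 | step 6 | 1-{(1R,4R,5S)-9-hydroxy-1,3,5-trimethyl-4-[4-(trimethylsilyl)but-3-yn-1-yl]bicyclo[3.3.1]non-2-en-9-yl}ethan-1-one (either configuration at C9) | C[Si](C)(C)C#CCC[C@@H]1C(C)=C[C@@]2(C)CCC[C@]1(C)C2(O)C(C)=O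
F7 | step 6 | 1-{(1R,4R,5S)-1,3,5-trimethyl-4-[4-(trimethylsilyl)but-3-yn-1-yl]bicyclo[3.3.1]non-2-en-9-yl}ethan-1-one (mixture of C9 epimers) | C[Si](C)(C)C#CCC[C@@H]1C(C)=C[C@@]2(C)CCC[C@]1(C)C2C(C)=O
F0 | step 10 | none | none
F8 | step 13 | (1S,3S,4S,4aR,8S,8aS)-4-(but-3-yn-1-yl)-8-({[tert-butyl(dimethyl)silyl]oxy}methyl)-3,4a,8-trimethyldecahydronaphthalene-1,3-diol | C#CCC[C@@H]1[C@@](C)(O)C[C@H](O)[C@@H]2[C@@](C)(CO[Si](C)(C)C(C)(C)C)CCC[C@@]12C
A1 | alternative 1 | methyl (2E,8E)-4-{[tert-butyl(dimethyl)silyl]oxy}-7-{2-[(4-methoxybenzyl)oxy]ethyl}-2,8-dimethyl-6-oxoundeca-2,8,10-trienoate (acyclic trienoate) | C=C/C=C(C)/[C@H](CCOCc1ccc(OC)cc1)C(=O)C[C@@H](O[Si](C)(C)C(C)(C)C)/C=C(\C)C(=O)OC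
A2 | alternative 1 | trans-fused octalin ester (Diels–Alder adduct) | COc1ccc(COCC[C@H]2[C@]3(C)C=CC[C@](C)(C(=O)OC)[C@H]3[C@H](O[Si](C)(C)C(C)(C)C)CC2=O)cc1
A3 | alternative 2 | [(1S)-2-ethenyl-1,3-dimethylcyclohex-2-en-1-yl]methyl but-2-ynoate | CC#CC(=O)OC[C@@]1(C)CCCC(C)=C1C=C
A4 | alternative 2 | lactone-bridged cyclohexa-1,4-diene (ring B 5,8-diene) | O=C1OC[C@@]2(C)CCC[C@@]3(C)C1=C(C)CC=C23
A5 | alternative 3 | silylene-bridged trienol ether (C5 and C8 cis on the central double bond) | C#CCC/C=C(C)/C=C1/O[Si](C(C)(C)C)(C(C)(C)C)OC[C@@]2(C)CCCC(C)=C12
A6 | alternative 3 | silylene-bridged cyclohexa-1,3-dienol ether (ring B 5,7-diene) | C#CCC[C@H]1[C@]2(C)CCC[C@](C)(CO[Si](C(C)(C)C)(C(C)(C)C)O3)C2=C3C=C1C
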